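The seven-membered ring is disconnected at C1–C2 and C3–C4. Ring atoms C1 (quaternary), C7 and C6 are carried as a cyclopropane made from geraniol by enantioselective intramolecular cyclopropanation; C5 and C4 are a silyloxyvinyl group on C6; C2 and C3 come from acetylene. One rhodium-catalysed (5+2) cycloaddition opens the C1–C6 bond, forms both new ring bonds and closes the cycloheptadiene while C1 and C7 keep their configuration, and it delivers the enol silane across C5–C6, the position that is allylated next. The precursor is the trans 1-(1-silyloxyvinyl)-3-(silyloxymethyl)-2-methyl-2-(4-methylpent-3-enyl)cyclopropane.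

Key step: step 8

Remark (numbering): ring atoms carry the target numbering throughout: C1 quaternary, C2 CH2, C3=C4 alkene with CH2OH on C4, C5 ketone, C6 acetonyl carbon, C7 enol-ester carbon.
Remark (structure correction): cycloadduct 13 is a 2-silyloxycyclohepta-1,4-diene, because its enol ether carbon lies between the ring CH2 and the =CH attached to C7; a 1-silyloxy locant would put it next to C7 and does not fit the cycloaddition.
Remark (assumption): Rh2(5R-MEPY)4, dirhodium tetrakis[methyl (5R)-2-oxopyrrolidine-5-carboxylate], is assumed to select the same alkene face for the geranyl ester as for the prenyl ester; if the sense is opposite, the 5S catalyst is used.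
Remark (assumption): no reagent is known to control the face of a singlet-oxygen ene reaction at the remote side-chain alkene, so the C–OOH centre is secured by separation of epimers in step 18.
Remark (precursor design): both silyl groups are TBS; the enol ether survives the rhodium step and is later cleaved selectively by methyllithium.

Step 1
Reactants: 1 geraniol; 2 bromoacetyl bromide
Product: 3 geranyl bromoacetate
Conditions: NaHCO3, MeCN, 0 °C
Reagents that add atoms: none
Why: O-acylation of the primary allylic alcohol by the acid bromide (esterification) with bicarbonate as acid scavenger; no stereocentre is involved.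

Step 2
Reactants: 3 geranyl bromoacetate
Product: 5 geranyl diazoacetate, via N-alkylated ditosylhydrazide 4 (not isolated)
Conditions: TsNHNHTs, DBU, THF, 0 °C
Reagents that add atoms: N,N'-ditosylhydrazine, Cc1ccc(cc1)S(=O)(=O)NNS(=O)(=O)c1ccc(C)cc1
Why: Diazoacetate synthesis by N-alkylation of the bis-sulfonylhydrazine and base-induced loss of two sulfinate ions, under conditions that leave both alkenes alone.

Step 3
Reactants: 5 geranyl diazoacetate
Product: 6 cyclopropane-fused lactone (1R,5S,6R)
Conditions: Rh2(5R-MEPY)4 (1 mol %), CH2Cl2, 40 °C, slow addition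
Reagents that add atoms: none
Why: Rhodium-carbene intramolecular cyclopropanation of the allylic 2,3-alkene (carboxamidate catalysts prefer it to the remote alkene); the concerted syn addition turns the E geometry into methyl cis to the lactone CH2O carbon and the chiral ligands choose the alkene face, which fixes ring C1 and C7 and, provisionally, C6.

Step 4
Reactants: 6 cyclopropane-fused lactone
Product: 7 methyl hemiketal (lactol)
Conditions: MeLi (1.05 equiv), THF, −78 °C; aq. NH4Cl
Reagents that add atoms: methyllithium, [Li]C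
Why: Nucleophilic addition of one equivalent of methyllithium to the γ-lactone, whose lithium hemiketal does not collapse at −78 °C, so a second addition is avoided and the cyclopropane centres are untouched.

Step 5
Reactants: 7 methyl hemiketal
Product: 9 cis TBS-ether methyl ketone, via open hydroxy ketone 8 (not isolated)
Conditions: TBSCl, imidazole, DMF, 23 °C
Reagents that add atoms: tert-butyldimethylsilyl chloride, CC(C)(C)[Si](C)(C)Cl
Why: O-silylation of the primary hydroxyl of the open keto tautomer, which reacts much faster than the tertiary hemiketal hydroxyl and so drains the ring–chain equilibrium.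

Step 6
Reactants: 9 cis TBS-ether methyl ketone
Product: 10 trans TBS-ether methyl ketone
Conditions: NaOMe, MeOH, 50 °C
Reagents that add atoms: none
Why: Base-mediated epimerisation through the ketone enolate at cyclopropane carbon C6 (thermodynamic control), which moves the acetyl group off the face that also carries CH2OTBS and methyl; the cis isomer, if any remains, is recycled.

Step 7
Reactants: 10 trans TBS-ether methyl ketone
Product: 11 silyloxyvinylcyclopropane
Conditions: TBSOTf, Et3N, CH2Cl2, 0 °C
Reagents that add atoms: tert-butyldimethylsilyl trifluoromethanesulfonate, CC(C)(C)[Si](C)(C)OS(=O)(=O)C(F)(F)F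
Why: Soft enolisation and O-silylation, regioselective for the methyl side because an enol double bond exocyclic to the cyclopropane is strongly disfavoured.

Step 8
Reactants: 11 silyloxyvinylcyclopropane; 12 acetylene
Product: 13 2-silyloxycyclohepta-1,4-diene
Conditions: [RhCl(CO)2]2 (5 mol %), acetylene (1 atm), ClCH2CH2Cl, 60 °C
Reagents that add atoms: none
Why: The chlorocarbonylrhodium fragment (monovalent rhodium) binds the enol ether alkene in its s-cis rotamer, inserts into the adjoining C1–C6 cyclopropane bond to give a σ-alkyl/π-allyl rhodacyclohexene, inserts acetylene at the allyl terminus C4 (C3–C4 bond) and forms C1–C2 by reductive elimination. The closest known reaction type is the rhodium-catalysed intermolecular (5+2) cycloaddition of oxygen-substituted vinylcyclopropanes with alkynes. The seven-membered ring closes in the reductive elimination, by contraction of the eight-membered rhodacycle that results from enlarging the first metallacycle with the alkyne. No stereocentre is created: C1 and C7 are carried through with retention because only the C1–C6 bond is traded for C1–C2 at rhodium-bound C1, and C6 becomes trigonal. The step needs insertion into C1–C6 and not into C6–C7; the rotamer that leads to C1–C6 insertion stacks the alkene terminus over C7 on the face that carries only hydrogen (vinyl trans to CH2OTBS), whereas the rotamer for C6–C7 insertion pushes it into the chain on C1, and C1–C6 is the longest and most substituted ring bond. Acetylene is kept in excess at 1 atm so that its capture outruns β-hydride loss from the tertiary alkylrhodium intermediate.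

Step 9
Reactants: 13 2-silyloxycyclohepta-1,4-diene
Product: 15 6-allyl cyclohept-3-enone, via lithium enolate 14 (not isolated)
Conditions: MeLi, THF, 0 to 23 °C; then DMPU, allyl bromide, −78 to −40 °C
Reagents that add atoms: allyl bromide, C=CCBr
Why: Cleavage of the enol Si–O bond by methyllithium releases the regiodefined C5–C6 lithium enolate (the primary silyl ether is inert), and SN2 C-allylation anti to the neighbouring C7 CH2OTBS group sets C6 trans to C7, fast alkylation at low temperature limiting proton transfer from C4.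

Step 10
Reactants: 15 6-allyl cyclohept-3-enone
Product: 16 6-allyl cyclohept-2-enone
Conditions: DBU, CH2Cl2, 23 °C
Reagents that add atoms: none
Why: Base-catalysed 1,3-prototropic shift through the extended dienolate moves the C2=C3 alkene into conjugation as C3=C4 (thermodynamic control, unconverted isomer recycled), and the same conditions equilibrate C6 to the more stable trans arrangement.

Step 11
Reactants: 16 6-allyl cyclohept-2-enone
Product: 17 6-acetonyl cyclohept-2-enone
Conditions: PdCl2 (10 mol %), CuCl, O2 (1 atm), DMF/H2O, 23 °C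
Reagents that add atoms: water, O
Why: Tsuji–Wacker oxidation, in which Markovnikov hydroxypalladation of the only monosubstituted alkene and β-hydride elimination give the methyl ketone while the trisubstituted and the conjugated alkenes stay uncoordinated.

Step 12
Reactants: 17 6-acetonyl cyclohept-2-enone
Product: 18 primary alcohol
Conditions: HF·pyridine, pyridine, THF, 0 to 23 °C
Reagents that add atoms: none
Why: Fluoride-mediated Si–O cleavage under buffered non-basic conditions, which avoids aldol and oxa-Michael reactions of the keto-enone.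

Step 13
Reactants: 18 primary alcohol
Product: 19 C7 aldehyde
Conditions: Dess–Martin periodinane, pyridine, CH2Cl2, 0 °C
Reagents that add atoms: none
Why: Dess–Martin oxidation of the primary alcohol under buffered conditions, at which the aldehyde and ketones should not enolise, so C6 and C7 keep their configuration.

Step 14
Reactants: 19 C7 aldehyde
Product: 20 E-alkenylboronic pinacol ester
Conditions: CrCl2, Cl2CHB(pin), LiI, THF, 23 °C
Reagents that add atoms: 2-(dichloromethyl)-4,4,5,5-tetramethyl-1,3,2-dioxaborolane, ClC(Cl)B1OC(C)(C)C(C)(C)O1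
Why: Takai–Utimoto olefination, in which the geminal dichromium reagent adds to the aldehyde far faster than to the ketones or the enone and anti-elimination of the β-oxidochromium intermediate gives the E alkene.

Step 15
Reactants: 20 E-alkenylboronic pinacol ester
Product: 21 potassium E-alkenyltrifluoroborate
Conditions: KHF2, MeOH/H2O, 23 °C
Reagents that add atoms: potassium hydrogen difluoride, [K+].F[H-]F
Why: Ligand exchange at boron (pinacol for fluoride) gives the air-stable trifluoroborate needed for the copper coupling without touching the alkene geometry.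

Step 16
Reactants: 21 potassium E-alkenyltrifluoroborate; 22 3-methylbut-2-enoic acid
Product: 23 E-enol 3-methylbut-2-enoate
Conditions: Cu(OAc)2 (20 mol %), DMAP, 4 Å MS, O2 (1 atm), CH2Cl2, 30 °C
Reagents that add atoms: none
Why: Chan–Lam–Evans oxidative C–O coupling, in which the alkenyl group passes from boron to a divalent copper carboxylate and, after oxidation by O2 to trivalent copper, reductive elimination forms the C–O bond with retention of the E geometry near room temperature, so the diketone meets no strong base.

Step 17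
Reactants: 23 E-enol 3-methylbut-2-enoate
Product: 24 C4-hydroxymethyl enone
Conditions: aq. CH2O, PBu3 (20 mol %), THF, 23 °C
Reagents that add atoms: formaldehyde, C=O
Why: Morita–Baylis–Hillman reaction, in which the phosphine adds reversibly to C3, the phosphonium enolate adds at C4 to formaldehyde and loss of the phosphine restores the C3=C4 alkene, creating no stereocentre under near-neutral conditions meant to spare the enol ester.

Step 18
Reactants: 24 C4-hydroxymethyl enone
Product: 25 target hydroperoxide
Conditions: O2, visible light, tetraphenylporphyrin, CH2Cl2, 0 °C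
Reagents that add atoms: dioxygen, O=O
Why: Schenck ene reaction of singlet oxygen with the most electron-rich, trisubstituted side-chain alkene (the enone, enoate and enol ester alkenes are far less reactive), hydrogen abstraction from a geminal methyl giving the secondary allylic hydroperoxide; the new C–OOH centre is too remote for substrate control, so both epimers and the tertiary regioisomer should form and the (S) epimer is isolated by preparative HPLC.

Compound list
1 | geraniol, (2E)-3,7-dimethylocta-2,6-dien-1-ol | CC(C)=CCC/C(C)=C/CO | starting material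
2 | bromoacetyl bromide | BrCC(Br)=O | starting material
3 | geranyl bromoacetate | CC(C)=CCC/C(C)=C/COC(=O)CBr | intermediate
4 | geranyl [1,2-bis(4-methylbenzenesulfonyl)hydrazinyl]acetate (N-alkylated ditosylhydrazide) | CC(C)=CCC/C(C)=C/COC(=O)CN(NS(=O)(=O)c1ccc(C)cc1)S(=O)(=O)c1ccc(C)cc1 | intermediate
5 | geranyl diazoacetate | CC(C)=CCC/C(C)=C/COC(=O)C=[N+]=[N-] | intermediate
6 | (1R,5S,6R)-6-methyl-6-(4-methylpent-3-en-1-yl)-3-oxabicyclo[3.1.0]hexan-2-one | O=C1OC[C@H]2[C@@H]1[C@]2(C)CCC=C(C)C | intermediate
7 | (1R,5S,6R)-2,6-dimethyl-6-(4-methylpent-3-en-1-yl)-3-oxabicyclo[3.1.0]hexan-2-ol, both C2 epimers | CC1(O)OC[C@H]2[C@@H]1[C@]2(C)CCC=C(C)C | intermediate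
8 | 1-[(1R,2R,3S)-3-(hydroxymethyl)-2-methyl-2-(4-methylpent-3-en-1-yl)cyclopropyl]ethan-1-one | CC(=O)[C@@H]1[C@H](CO)[C@@]1(C)CCC=C(C)C | intermediate
9 | 1-[(1R,2R,3S)-3-{[(tert-butyldimethylsilyl)oxy]methyl}-2-methyl-2-(4-methylpent-3-en-1-yl)cyclopropyl]ethan-1-one (acetyl cis to CH2OTBS) | CC(=O)[C@@H]1[C@H](CO[Si](C)(C)C(C)(C)C)[C@@]1(C)CCC=C(C)C | intermediate
10 | 1-[(1S,2R,3S)-3-{[(tert-butyldimethylsilyl)oxy]methyl}-2-methyl-2-(4-methylpent-3-en-1-yl)cyclopropyl]ethan-1-one (acetyl trans to CH2OTBS) | CC(=O)[C@H]1[C@H](CO[Si](C)(C)C(C)(C)C)[C@@]1(C)CCC=C(C)C | intermediate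
11 | tert-butyl({(1S,2R,3S)-3-{1-[(tert-butyldimethylsilyl)oxy]ethenyl}-2-methyl-2-(4-methylpent-3-en-1-yl)cyclopropyl}methoxy)dimethylsilane | C=C(O[Si](C)(C)C(C)(C)C)[C@H]1[C@H](CO[Si](C)(C)C(C)(C)C)[C@@]1(C)CCC=C(C)C | intermediate
12 | acetylene | C#C | starting material
13 | (6S,7S)-2-[(tert-butyldimethylsilyl)oxy]-7-{[(tert-butyldimethylsilyl)oxy]methyl}-6-methyl-6-(4-methylpent-3-en-1-yl)cyclohepta-1,4-diene | CC(C)=CCC[C@@]1(C)C=CCC(O[Si](C)(C)C(C)(C)C)=C[C@@H]1CO[Si](C)(C)C(C)(C)C | intermediate
14 | lithium (6S,7S)-7-{[(tert-butyldimethylsilyl)oxy]methyl}-6-methyl-6-(4-methylpent-3-en-1-yl)cyclohepta-1,4-dien-2-olate | CC(C)=CCC[C@@]1(C)C=CCC(O[Li])=C[C@@H]1CO[Si](C)(C)C(C)(C)C | intermediate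
15 | (5S,6S,7S)-6-{[(tert-butyldimethylsilyl)oxy]methyl}-5-methyl-5-(4-methylpent-3-en-1-yl)-7-(prop-2-en-1-yl)cyclohept-3-en-1-one | CC(C)=CCC[C@@]1(C)C=CCC(=O)[C@@H](CC=C)[C@@H]1CO[Si](C)(C)C(C)(C)C | intermediate
16 | (5S,6S,7S)-6-{[(tert-butyldimethylsilyl)oxy]methyl}-5-methyl-5-(4-methylpent-3-en-1-yl)-7-(prop-2-en-1-yl)cyclohept-2-en-1-one | CC(C)=CCC[C@@]1(C)CC=CC(=O)[C@@H](CC=C)[C@@H]1CO[Si](C)(C)C(C)(C)C | intermediate
17 | (5S,6S,7S)-6-{[(tert-butyldimethylsilyl)oxy]methyl}-5-methyl-5-(4-methylpent-3-en-1-yl)-7-(2-oxopropyl)cyclohept-2-en-1-one | CC(C)=CCC[C@@]1(C)CC=CC(=O)[C@@H](CC(C)=O)[C@@H]1CO[Si](C)(C)C(C)(C)C | intermediate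
18 | (5S,6S,7S)-6-(hydroxymethyl)-5-methyl-5-(4-methylpent-3-en-1-yl)-7-(2-oxopropyl)cyclohept-2-en-1-one | CC(C)=CCC[C@@]1(C)CC=CC(=O)[C@@H](CC(C)=O)[C@@H]1CO | intermediate
19 | (1S,2S,7S)-2-methyl-2-(4-methylpent-3-en-1-yl)-6-oxo-7-(2-oxopropyl)cyclohept-4-ene-1-carbaldehyde | CC(C)=CCC[C@@]1(C)CC=CC(=O)[C@@H](CC(C)=O)[C@@H]1C=O | intermediate
20 | (5S,6S,7S)-5-methyl-5-(4-methylpent-3-en-1-yl)-7-(2-oxopropyl)-6-[(E)-2-(4,4,5,5-tetramethyl-1,3,2-dioxaborolan-2-yl)ethenyl]cyclohept-2-en-1-one | CC(C)=CCC[C@@]1(C)CC=CC(=O)[C@@H](CC(C)=O)[C@@H]1/C=C/B2OC(C)(C)C(C)(C)O2 | intermediate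
21 | potassium trifluoro{(E)-2-[(1S,2S,7S)-2-methyl-2-(4-methylpent-3-en-1-yl)-6-oxo-7-(2-oxopropyl)cyclohept-4-en-1-yl]ethenyl}borate | CC(C)=CCC[C@@]1(C)CC=CC(=O)[C@@H](CC(C)=O)[C@@H]1/C=C/[B-](F)(F)F.[K+] | intermediate
22 | 3-methylbut-2-enoic acid | CC(C)=CC(=O)O | starting material
23 | (E)-2-[(1S,2S,7S)-2-methyl-2-(4-methylpent-3-en-1-yl)-6-oxo-7-(2-oxopropyl)cyclohept-4-en-1-yl]ethenyl 3-methylbut-2-enoate | CC(C)=CCC[C@@]1(C)CC=CC(=O)[C@@H](CC(C)=O)[C@@H]1/C=C/OC(=O)C=C(C)C | intermediate
24 | (E)-2-[(1S,2S,7S)-5-(hydroxymethyl)-2-methyl-2-(4-methylpent-3-en-1-yl)-6-oxo-7-(2-oxopropyl)cyclohept-4-en-1-yl]ethenyl 3-methylbut-2-enoate | CC(C)=CCC[C@@]1(C)CC=C(CO)C(=O)[C@@H](CC(C)=O)[C@@H]1/C=C/OC(=O)C=C(C)C | intermediate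
25 | (E)-2-[(1S,2S,7S)-2-[(3S)-3-hydroperoxy-4-methylpent-4-en-1-yl]-5-(hydroxymethyl)-2-methyl-6-oxo-7-(2-oxopropyl)cyclohept-4-en-1-yl]ethenyl 3-methylbut-2-enoate | C=C(C)[C@H](CC[C@@]1(C)CC=C(CO)C(=O)[C@@H](CC(C)=O)[C@@H]1/C=C/OC(=O)C=C(C)C)OO | target

Total step count: 18. Longest linear sequence: 18 steps, from geraniol.

Steps most likely to fail

Step 8. Rhodium may insert into the C6–C7 bond instead, where the metal-bound carbon is only secondary, or the tertiary alkylrhodium may lose a β-hydrogen before acetylene is taken up, so that a regioisomeric diene or open-chain trienes result. The fallback avoids cyclopropane opening and closes the ring by olefin metathesis; it sets out from geraniol 1 and comes back at enone 16. Geraniol is esterified with commercial 4-[(4-methoxybenzyl)oxy]butanoic acid (DCC, DMAP) to give geranyl ester F1. An enantioselective Ireland–Claisen rearrangement joins C7 to C1 and gives acid F2; it runs through the boron ketene acetal made with chiral 2-bromo-4,5-diphenyl-1,3-bis(4-methylbenzenesulfonyl)-1,3,2-diazaborolidine and an amine base, with the side chain cis to the allyloxy oxygen and the homoprenyl group equatorial in the chair transition state, and the reagent antipode sets the absolute configuration. LiAlH4 gives alcohol F3 and TBSCl/imidazole gives silyl ether F4. DDQ removes the 4-methoxybenzyl group to give alcohol F5, Dess–Martin oxidation gives aldehyde F6, allylmagnesium bromide gives homoallylic alcohol F7, and a second Dess–Martin oxidation gives allyl ketone F8. Ring-closing metathesis (second-generation Hoveyda–Grubbs catalyst, dilute CH2Cl2, 40 °C) closes C2=C3 to give cycloheptenone F9; the catalyst should load on the unhindered allyl terminus, from which only the vinyl group on C1 is within reach of a favourable ring size. DBU conjugates the alkene to give enone F10, and kinetic deprotonation (LDA, THF, −78 °C) with allyl bromide alkylates C6 anti to C7 to give 16.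

Step 18. Singlet oxygen attacks both faces of the side-chain alkene and abstracts hydrogen on either side of it, so the (S)-hydroperoxide comes with its C-epimer and the tertiary allylic hydroperoxide, and the two secondary epimers may not separate. The fallback secures the epimer through covalent derivatives; it sets out from 24 and comes back at 25. The crude photooxygenation mixture is treated with 2-methoxypropene and pyridinium p-toluenesulfonate, which caps each hydroperoxide as a stable peroxyketal and the primary alcohol as a mixed ketal. The derivatives are separated by chromatography, and the (S) compound, bis(2-methoxypropan-2-yl) derivative F11, is unmasked with AcOH/THF/H2O. This does not raise the facial selectivity; it only makes the isolation reliable.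

Step 17. The phosphine may add too slowly to the hindered seven-membered enone, and long exposure to the basic phosphonium enolate in a wet medium may cleave the enol ester. The fallback installs the carbon by cross-coupling; it sets out from 23 and comes back at 24. α-Iodination of the enone (I2, pyridine, CH2Cl2) gives α-iodoenone F12, and Stille coupling with (tributylstannyl)methanol (Pd(PPh3)4, dioxane, 80 °C) gives 24.

Further compounds
F1 | step 8 | geranyl 4-[(4-methoxybenzyl)oxy]butanoate | CC(C)=CCC/C(C)=C/COC(=O)CCCOCc1ccc(OC)cc1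
F2 | step 8 | (2S,3S)-2-{2-[(4-methoxybenzyl)oxy]ethyl}-3,7-dimethyl-3-vinyloct-6-enoic acid | CC(C)=CCC[C@@](C)(C=C)[C@@H](C(=O)O)CCOCc1ccc(OC)cc1
F3 | step 8 | (2S,3S)-2-{2-[(4-methoxybenzyl)oxy]ethyl}-3,7-dimethyl-3-vinyloct-6-en-1-ol | CC(C)=CCC[C@@](C)(C=C)[C@@H](CO)CCOCc1ccc(OC)cc1
F4 | step 8 | tert-butyl{[(2S,3S)-2-{2-[(4-methoxybenzyl)oxy]ethyl}-3,7-dimethyl-3-vinyloct-6-en-1-yl]oxy}dimethylsilane | CC(C)=CCC[C@@](C)(C=C)[C@@H](CO[Si](C)(C)C(C)(C)C)CCOCc1ccc(OC)cc1
F5 | step 8 | (3S,4S)-3-{[(tert-butyldimethylsilyl)oxy]methyl}-4,8-dimethyl-4-vinylnon-7-en-1-ol | CC(C)=CCC[C@@](C)(C=C)[C@@H](CO[Si](C)(C)C(C)(C)C)CCO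
F6 | step 8 | (3S,4S)-3-{[(tert-butyldimethylsilyl)oxy]methyl}-4,8-dimethyl-4-vinylnon-7-enal | CC(C)=CCC[C@@](C)(C=C)[C@@H](CO[Si](C)(C)C(C)(C)C)CC=O
F7 | step 8 | (6S,7S)-6-{[(tert-butyldimethylsilyl)oxy]methyl}-7,11-dimethyl-7-vinyldodeca-1,10-dien-4-ol, both C4 epimers | CC(C)=CCC[C@@](C)(C=C)[C@@H](CO[Si](C)(C)C(C)(C)C)CC(O)CC=C
F8 | step 8 | (6S,7S)-6-{[(tert-butyldimethylsilyl)oxy]methyl}-7,11-dimethyl-7-vinyldodeca-1,10-dien-4-one | CC(C)=CCC[C@@](C)(C=C)[C@@H](CO[Si](C)(C)C(C)(C)C)CC(=O)CC=C
F9 | step 8 | (5S,6S)-6-{[(tert-butyldimethylsilyl)oxy]methyl}-5-methyl-5-(4-methylpent-3-en-1-yl)cyclohept-3-en-1-one | CC(C)=CCC[C@@]1(C)C=CCC(=O)C[C@@H]1CO[Si](C)(C)C(C)(C)C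
F10 | step 8 | (5S,6S)-6-{[(tert-butyldimethylsilyl)oxy]methyl}-5-methyl-5-(4-methylpent-3-en-1-yl)cyclohept-2-en-1-one | CC(C)=CCC[C@@]1(C)CC=CC(=O)C[C@@H]1CO[Si](C)(C)C(C)(C)C
F11 | step 18 | bis(2-methoxypropan-2-yl) derivative of 25 (peroxyketal at the (3S)-hydroperoxide and mixed ketal at the C4 CH2OH) | C=C(C)[C@H](CC[C@@]1(C)CC=C(COC(C)(C)OC)C(=O)[C@@H](CC(C)=O)[C@@H]1/C=C/OC(=O)C=C(C)C)OOC(C)(C)OC
F12 | step 17 | (E)-2-[(1S,2S,7S)-5-iodo-2-methyl-2-(4-methylpent-3-en-1-yl)-6-oxo-7-(2-oxopropyl)cyclohept-4-en-1-yl]ethenyl 3-methylbut-2-enoate | CC(C)=CCC[C@@]1(C)CC=C(I)C(=O)[C@@H](CC(C)=O)[C@@H]1/C=C/OC(=O)C=C(C)C
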